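**Strategy**

The target is cut at both triple bonds, C7≡C8 and C7'≡C8', each flanked by the hindered tetrasubstituted C5=C6 alkene of a cyclohexene ring and by the all-E C20 chain, whose end carbons C8 and C8' are the formyl carbons of crocetindial. One operation joins two lithiated C10 ring sulfones to the dial and, after phosphorylation, removes phosphate and then benzenesulfinate with KOtBu, so both alkynes form while C6 and the chain geometry stay untouched. The precursor is (3S,4S)-3,4-dihydroxy-β-cyclogeranyl phenyl sulfone from safranal, its trans-diol tied as a cyclic tetraisopropyldisiloxane so that the C4–O bond cannot align with the C7 carbanion.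

Key step: step 6

Numbering used: ring C1 (gem-dimethyl), C2 (CH2), C3 and C4 (carbinols), C5 (methyl-bearing), C6; chain C7 to C15; primes for the second half.

Remark 1: crocetindial is taken as the purchased all-E compound and handled cold, in the dark, under argon.

Remark 2: the sense of induction in step 3 is assigned by analogy with indene and 2,2-dimethylchromene under the same catalyst; it is to be confirmed on diol 7 (Mosher esters), and the (S,S)-complex would be used if the sense proved opposite.

Remark 3: the diol is carried as one cyclic disiloxane instead of two separate bulky silyl ethers. Vicinal trans-bis(silyl ethers) can populate the diaxial conformer, in which C4–O is aligned with the allyl π system; two disiloxanes should also cleave more easily than four hindered secondary silyl ethers.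

Remark 4: no thermal or iodine equilibration is planned after deprotection, because in 7,8-didehydro polyenes the 9Z isomers are thermodynamically competitive with all-E. The geometry delivered by crocetindial is preserved instead.

Remark 5: because two identical chiral halves are joined, residual minor enantiomer of the sulfone should end up mainly in a separable meso-type diastereomer, raising the enantiomeric purity of the C2-symmetric product.

**Route**

Step 1
Reactants: 1 safranal (2,6,6-trimethylcyclohexa-1,3-diene-1-carbaldehyde)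
Product: 2 safranol, (2,6,6-trimethylcyclohexa-1,3-dien-1-yl)methanol
Conditions: NaBH4, CeCl3·7H2O, MeOH, 0 °C
Reagents that add atoms: none
Why: Luche 1,2-reduction of a conjugated aldehyde, in which the hard alkoxyborohydride attacks only the carbonyl carbon and leaves the ring diene intact.

Step 2
Reactants: 2 safranol; 3 sodium benzenesulfinate
Product: 5 safranyl phenyl sulfone, via safranyl bromide 4 (not isolated)
Conditions: PBr3, pyridine (cat.), THF, −20 °C; then PhSO2Na, DMF, 0 °C to rt
Reagents that add atoms: sodium benzenesulfinate (compound 3), [Na+].[O-]S(=O)c1ccccc1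
Why: Conversion of the primary allylic alcohol into the bromide followed by SN2 S-alkylation of the sulfinate at the unhindered primary carbon, the standard entry to cyclogeranyl aryl sulfones, should leave the conjugated ring diene in place.

Step 3
Reactants: 5 safranyl phenyl sulfone
Product: 6 (3S,4R)-3,4-epoxy-β-cyclogeranyl phenyl sulfone (cis-fused oxirane on C3/C4)
Conditions: (R,R)-[N,N'-bis(3,5-di-tert-butylsalicylidene)cyclohexane-1,2-diaminato]MnCl (5 mol %, trivalent manganese), mCPBA, NMO, CH2Cl2, −78 °C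
Reagents that add atoms: mCPBA, OOC(=O)c1cccc(Cl)c1
Why: Jacobsen–Katsuki epoxidation, in which the oxomanganese species attacks the cis-disubstituted C3=C4 bond of the conjugated diene at C3 rather than the shielded tetrasubstituted C5=C6 bond, and the (R,R)-ligand is expected to deliver oxygen to the face that sets both new centres as 3S,4R.

Step 4
Reactants: 6 (3S,4R)-epoxy sulfone
Product: 7 (3S,4S)-3,4-dihydroxy-β-cyclogeranyl phenyl sulfone (trans-diol)
Conditions: HClO4 (cat.), THF–H2O (3:1), 0 °C
Reagents that add atoms: water, O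
Why: Acid-catalysed anti opening of a vinyl epoxide (borderline SN2 at the allylic carbon), in which water attacks C4, activated by the C5=C6 π bond and free of a syn-axial methyl group, from the face opposite the oxirane oxygen, so C4 is inverted to 4S while C3 keeps its configuration; the electron-withdrawing sulfonylmethyl group on C6 and the C1 gem-dimethyl group disfavour a free allyl cation and attack at C6 or C3.

Step 5
Reactants: 7 (3S,4S)-diol sulfone
Product: 8 (3S,4S)-3,4-O-(1,1,3,3-tetraisopropyldisiloxane-1,3-diyl)-3,4-dihydroxy-β-cyclogeranyl phenyl sulfone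
Conditions: iPr2Si(Cl)OSi(Cl)iPr2, imidazole, DMF, 0 °C to rt
Reagents that add atoms: 1,3-dichloro-1,1,3,3-tetraisopropyldisiloxane, CC(C)[Si](Cl)(C(C)C)O[Si](Cl)(C(C)C)C(C)C
Why: Double silylation of a vicinal trans-diequatorial diol closes the seven-membered disiloxane ring, as is well known for trans-diols of inositols and pyranosides, without touching the stereocentres and locking C4–O pseudo-equatorial.

Step 6
Reactants: 8 disiloxane-protected sulfone (2.4 equiv); 9 crocetindial (all-E C20 dialdehyde, 1 equiv)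
Product: 14 3,4:3',4'-bis-O-(tetraisopropyldisiloxanediyl) ether of the target, via lithiated sulfone 10 (not isolated), via bis(lithium alkoxide) adduct 11 (not isolated), via bis(diethyl phosphate) 12 (not isolated), via bis(vinyl sulfone) 13 (not isolated)
Conditions: n-BuLi, THF, −78 °C; 9 in THF, −78 °C; ClP(O)(OEt)2, −78 to −20 °C; KOtBu, THF, −78 to 0 °C; Ar, dark
Reagents that add atoms: none
Why: The C7 lithio sulfone 10, an allyl anion whose other terminus C5 is fully substituted, should add through C7 to each formyl carbon of 9 in the 1,2 mode; diethyl chlorophosphate traps the alkoxides of 11 before retro-addition, KOtBu removes H7 and expels phosphate (E1cB) to give the 7-sulfonyl 7,8-alkenes 13, and a second base-induced loss of benzenesulfinate together with H8 gives both C7≡C8 bonds. The closest known reaction type is the one-pot sulfone–aldehyde double elimination to conjugated enynes, run here at both ends of a dialdehyde, combined with the established addition of lithiated cyclogeranyl sulfones to polyenals. No ring is closed and no stereocentre is created: the transient centres at C7 and C8 vanish, and C3, C4 and the all-E chain are spectators. The step needs 1,2-addition to win over vinylogous loss of the C4 oxygen from carbanion 10; addition at −78 °C is fast, and the disiloxane tether holds the C4–O bond near the nodal plane of the allyl anion, where it cannot align for elimination. It also needs the last elimination to take H8 rather than an allylic ring hydrogen (H4 or a C5-methyl hydrogen); the sulfonyl group directs the base to the adjacent vinylic hydrogen, and only that path gains linear conjugation of both rings with the polyene.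

Step 7
Reactants: 14 bis(disiloxanediyl) ether
Product: 15 (3S,4S,3'S,4'S)-7,8,7',8'-tetradehydro-β,β-carotene-3,4,3',4'-tetrol (target, CNP0283832.1)
Conditions: Bu4NF, AcOH (1:1), THF, 0 °C to rt; Ar, dark; crystallisation below rt
Reagents that add atoms: none
Why: Fluoride-induced Si–O cleavage of both disiloxane tethers under acetic acid buffering should release the four carbinols without ionising the allylic C4 carbinols and without base- or heat-induced isomerisation, so the all-E geometry is retained.

**Compound list**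

1 | safranal, 2,6,6-trimethylcyclohexa-1,3-diene-1-carbaldehyde | CC1=C(C=O)C(C)(C)CC=C1 | starting material
2 | safranol, (2,6,6-trimethylcyclohexa-1,3-dien-1-yl)methanol | CC1=C(CO)C(C)(C)CC=C1 | intermediate
3 | sodium benzenesulfinate | [Na+].[O-]S(=O)c1ccccc1 | starting material
4 | safranyl bromide, 1-(bromomethyl)-2,6,6-trimethylcyclohexa-1,3-diene | CC1=C(CBr)C(C)(C)CC=C1 | intermediate
5 | safranyl phenyl sulfone, 2,6,6-trimethyl-1-[(phenylsulfonyl)methyl]cyclohexa-1,3-diene | CC1=C(CS(=O)(=O)c2ccccc2)C(C)(C)CC=C1 | intermediate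
6 | (3S,4R)-3,4-epoxy-β-cyclogeranyl phenyl sulfone; (1R,6S)-2,4,4-trimethyl-3-[(phenylsulfonyl)methyl]-7-oxabicyclo[4.1.0]hept-2-ene | CC1=C(CS(=O)(=O)c2ccccc2)C(C)(C)C[C@@H]3O[C@H]13 | intermediate
7 | (3S,4S)-3,4-dihydroxy-β-cyclogeranyl phenyl sulfone; (1S,2S)-3,5,5-trimethyl-4-[(phenylsulfonyl)methyl]cyclohex-3-ene-1,2-diol | CC1=C(CS(=O)(=O)c2ccccc2)C(C)(C)C[C@H](O)[C@H]1O | intermediate
8 | (3S,4S)-3,4-O-(1,1,3,3-tetraisopropyldisiloxane-1,3-diyl)-3,4-dihydroxy-β-cyclogeranyl phenyl sulfone (key-step precursor) | CC1=C(CS(=O)(=O)c2ccccc2)C(C)(C)C[C@@H]3O[Si](C(C)C)(C(C)C)O[Si](C(C)C)(C(C)C)O[C@@H]13 | intermediate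
9 | crocetindial, (2E,4E,6E,8E,10E,12E,14E)-2,6,11,15-tetramethylhexadeca-2,4,6,8,10,12,14-heptaenedial | O=C/C(C)=C/C=C/C(C)=C/C=C/C=C(C)/C=C/C=C(\C)C=O | starting material
10 | C7-lithiated sulfone 8 | CC1=C(C([Li])S(=O)(=O)c2ccccc2)C(C)(C)C[C@@H]3O[Si](C(C)C)(C(C)C)O[Si](C(C)C)(C(C)C)O[C@@H]13 | intermediate
11 | bis(lithium alkoxide) adduct, 7,7'-bis(phenylsulfonyl)-8,8'-diolate, mixture of C7/C8 epimers | CC1=C(C(S(=O)(=O)c2ccccc2)C(O[Li])/C(C)=C/C=C/C(C)=C/C=C/C=C(C)/C=C/C=C(\C)C(O[Li])C(S(=O)(=O)c2ccccc2)C4=C(C)[C@@H]5O[Si](C(C)C)(C(C)C)O[Si](C(C)C)(C(C)C)O[C@H]5CC4(C)C)C(C)(C)C[C@@H]3O[Si](C(C)C)(C(C)C)O[Si](C(C)C)(C(C)C)O[C@@H]13 | intermediate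
12 | bis(diethyl phosphate) of the 8,8'-diol, mixture of C7/C8 epimers | CC1=C(C(S(=O)(=O)c2ccccc2)C(OP(=O)(OCC)OCC)/C(C)=C/C=C/C(C)=C/C=C/C=C(C)/C=C/C=C(\C)C(OP(=O)(OCC)OCC)C(S(=O)(=O)c2ccccc2)C4=C(C)[C@@H]5O[Si](C(C)C)(C(C)C)O[Si](C(C)C)(C(C)C)O[C@H]5CC4(C)C)C(C)(C)C[C@@H]3O[Si](C(C)C)(C(C)C)O[Si](C(C)C)(C(C)C)O[C@@H]13 | intermediate
13 | bis(vinyl sulfone), 7,7'-bis(phenylsulfonyl)-7,8:7',8'-diene, C7=C8 geometry undefined | CC1=C(C(S(=O)(=O)c2ccccc2)=C/C(C)=C/C=C/C(C)=C/C=C/C=C(C)/C=C/C=C(\C)C=C(S(=O)(=O)c2ccccc2)C4=C(C)[C@@H]5O[Si](C(C)C)(C(C)C)O[Si](C(C)C)(C(C)C)O[C@H]5CC4(C)C)C(C)(C)C[C@@H]3O[Si](C(C)C)(C(C)C)O[Si](C(C)C)(C(C)C)O[C@@H]13 | intermediate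
14 | (3S,4S,3'S,4'S)-3,4:3',4'-bis-O-(1,1,3,3-tetraisopropyldisiloxane-1,3-diyl)-7,8,7',8'-tetradehydro-β,β-carotene-3,4,3',4'-tetrol (key-step product) | CC1=C(C#C/C(C)=C/C=C/C(C)=C/C=C/C=C(C)/C=C/C=C(\C)C#CC4=C(C)[C@@H]5O[Si](C(C)C)(C(C)C)O[Si](C(C)C)(C(C)C)O[C@H]5CC4(C)C)C(C)(C)C[C@@H]3O[Si](C(C)C)(C(C)C)O[Si](C(C)C)(C(C)C)O[C@@H]13 | intermediate
15 | (3S,4S,3'S,4'S)-7,8,7',8'-tetradehydro-β,β-carotene-3,4,3',4'-tetrol, all-E | CC1=C(C#C/C(C)=C/C=C/C(C)=C/C=C/C=C(C)/C=C/C=C(\C)C#CC2=C(C)[C@H](O)[C@@H](O)CC2(C)C)C(C)(C)C[C@H](O)[C@H]1O | target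

**Step count**

Total steps: 7. Longest linear sequence: 7 steps (1 to 15).

**Steps most likely to fail**

1. Step 6. The carbanion may revert from the aldehyde adduct or lose the C4 oxygen before phosphorylation. The base-induced second elimination may stall at the vinyl sulfone or remove an allylic ring hydrogen, giving allenic material, and prolonged exposure to alkoxide may scramble chain geometry. The fallback sets out from 8 and 9 and returns at 14, replacing the base-induced second elimination by a reductive one. Carbanion 10 is added to 9 as before and the mixture is quenched cold with NH4Cl to give the bis(β-hydroxy sulfone) F1. Dess–Martin oxidation gives the bis(β-keto sulfone) F2. NaH and ClP(O)(OEt)2 in THF give the bis(enol diethyl phosphate) F3. Reductive elimination of phosphate and sulfinate with sodium amalgam, Na(Hg), in THF–DMSO at −20 °C (Bartlett–Lythgoe alkyne synthesis) then gives 14.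

2. Step 3. Facial selectivity of oxygen transfer may be insufficient on this diene. The fallback sets out from 5 and returns at 7, replacing asymmetric catalysis by resolution. Epoxidation with racemic [N,N'-bis(3,5-di-tert-butylsalicylidene)cyclohexane-1,2-diaminato]MnCl under the same oxidant gives the racemic cis-epoxide F4. Hydrolysis as in step 4 gives the racemic trans-diol F5. Preparative chromatography on a chiral stationary phase (amylose tris(3,5-dimethylphenylcarbamate)) separates the enantiomers and supplies 7.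

3. Step 4. Partial ionisation at C4 during the acid-catalysed opening may erode anti stereospecificity, so that the C4 epimer forms alongside the trans-diol. The fallback sets out from 6 and returns at 7, setting C4 by directed reduction instead of by substitution. The hydrolysis mixture, holding 7 and its C4 epimer, the (3S,4R)-cis-diol F6, is oxidised selectively at the allylic carbinol with MnO2 in CH2Cl2 to the single (3S)-3-hydroxy-4-oxo-β-cyclogeranyl phenyl sulfone F7. Hydroxyl-directed reduction with Me4NBH(OAc)3 in MeCN–AcOH at −20 °C should deliver hydride to C4 from the side of the C3 oxygen and converge on trans-diol 7.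

Further compounds

F1 | step 6 | bis(β-hydroxy sulfone), 7,7'-bis(phenylsulfonyl)-8,8'-diol of the protected C40 skeleton, mixture of C7/C8 epimers | CC1=C(C(S(=O)(=O)c2ccccc2)C(O)/C(C)=C/C=C/C(C)=C/C=C/C=C(C)/C=C/C=C(\C)C(O)C(S(=O)(=O)c2ccccc2)C4=C(C)[C@@H]5O[Si](C(C)C)(C(C)C)O[Si](C(C)C)(C(C)C)O[C@H]5CC4(C)C)C(C)(C)C[C@@H]3O[Si](C(C)C)(C(C)C)O[Si](C(C)C)(C(C)C)O[C@@H]13
F2 | step 6 | bis(β-keto sulfone), 7,7'-bis(phenylsulfonyl)-8,8'-dione | CC1=C(C(S(=O)(=O)c2ccccc2)C(=O)/C(C)=C/C=C/C(C)=C/C=C/C=C(C)/C=C/C=C(\C)C(=O)C(S(=O)(=O)c2ccccc2)C4=C(C)[C@@H]5O[Si](C(C)C)(C(C)C)O[Si](C(C)C)(C(C)C)O[C@H]5CC4(C)C)C(C)(C)C[C@@H]3O[Si](C(C)C)(C(C)C)O[Si](C(C)C)(C(C)C)O[C@@H]13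
F3 | step 6 | bis(enol diethyl phosphate) of F2, C7=C8 geometry undefined | CC1=C(C(S(=O)(=O)c2ccccc2)=C(OP(=O)(OCC)OCC)/C(C)=C/C=C/C(C)=C/C=C/C=C(C)/C=C/C=C(\C)C(OP(=O)(OCC)OCC)=C(S(=O)(=O)c2ccccc2)C4=C(C)[C@@H]5O[Si](C(C)C)(C(C)C)O[Si](C(C)C)(C(C)C)O[C@H]5CC4(C)C)C(C)(C)C[C@@H]3O[Si](C(C)C)(C(C)C)O[Si](C(C)C)(C(C)C)O[C@@H]13
F4 | step 3 | racemic cis-3,4-epoxy-β-cyclogeranyl phenyl sulfone | CC1=C(CS(=O)(=O)c2ccccc2)C(C)(C)C[C@@H]3O[C@H]13.CC1=C(CS(=O)(=O)c2ccccc2)C(C)(C)C[C@H]3O[C@@H]13
F5 | step 3 | racemic trans-3,4-dihydroxy-β-cyclogeranyl phenyl sulfone | CC1=C(CS(=O)(=O)c2ccccc2)C(C)(C)C[C@H](O)[C@H]1O.CC1=C(CS(=O)(=O)c2ccccc2)C(C)(C)C[C@@H](O)[C@@H]1O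
F6 | step 4 | (3S,4R)-3,4-dihydroxy-β-cyclogeranyl phenyl sulfone (cis-diol, C4 epimer of 7) | CC1=C(CS(=O)(=O)c2ccccc2)C(C)(C)C[C@H](O)[C@@H]1O
F7 | step 4 | (3S)-3-hydroxy-4-oxo-β-cyclogeranyl phenyl sulfone | CC1=C(CS(=O)(=O)c2ccccc2)C(C)(C)C[C@H](O)C1=O
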